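## The problem

Target 16 is a flavanone. The phloroglucinol-type ring A is fused to the dihydropyranone ring C, and ring B is attached to C2, the only stereocentre, which is S. No second stereocentre exists to control C2, so its configuration must come from a chiral catalyst. It must also be guarded from then on, because base cleaves O1–C2 by a retro-oxa-Michael reaction and the achiral chalcone recloses without memory. Ring B is a 1,3,4,5-tetrasubstituted anisole whose 4'-methoxy group is flanked by two different five-carbon chains: a prenyl group at C5' and a (Z)-3-hydroxy-3-methylbut-1-enyl group at C3'. The Z-styrenyl tertiary allylic alcohol ionises in acid, drifts to the E isomer under metal hydride, radical or photochemical conditions and, like the prenyl group, is lost on hydrogenation. This rules out acetal and benzyl protection of O5 and O7. Ring A is much more nucleophilic than ring B, so electrophilic halogenation or prenylation of a finished flavanone would strike C6 and C8 rather than ring B. The opening lies in the stripped core 6: its C3'–H and C5'–H bonds are interchanged by rotation about C2–C1', sit next to the smallest substituent in the molecule, and are the only aromatic C–H bonds without a bulky neighbour once O5 and O7 carry triisopropylsilyl groups. A reaction that responds to steric access rather than electron density can therefore mark exactly the two carbons that bear the side chains.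

## Retrosynthesis

**O5–Si and O7–Si (16 to 15).** The last step should need neither acid, free base nor hydrogen, so the two phenolic O–H bonds of 16 are traced back to the O–Si bonds of 15.
- Methoxymethyl ethers would need acid that ionises the allylic alcohol, benzyl ethers would need hydrogenolysis that saturates both alkenes, and acetates would need basic solvolysis that opens ring C.
- Triisopropylsilyl is preferred to tert-butyldimethylsilyl for three reasons. The 7-O-silyl ether is a vinylogous silyl ester that must outlast two basic cross-couplings. The key step profits from bulk on ring A. The group has no Si–CH3 bond that an iridium boryl catalyst could attack.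
- The forward reaction must deliver fluoride while keeping the liberated phenoxides protonated.

**C5'–CH2 (15 to 13 and 14).** The aryl–allyl bond is cut to aryl boronate 13 and prenyl bromide 14.
- The reversed polarity (aryl halide plus prenyl metal) suffers from α/γ scrambling, and a cut inside the chain costs an extra step.
- An aryl group on a π-prenyl palladium complex is delivered to the unsubstituted allyl terminus.
- Making this the last C–C bond means only one boronate is left, so the cheap bromide 14 can be used in excess.
- The precursor is five carbons smaller. The forward reaction must be linear-selective and mild enough in base for C2, the silyl ethers and the allylic alcohol.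

**C3'–C1'' (13 to 9 and 12).** The aryl–alkenyl bond is cut to bis(boronate) 9 and Z-iodoalkene 12.
- A cut through the C=C bond would need an aryl aldehyde and a Z-selective olefination with a hindered tertiary carbinol partner. An alkyne route would need an aryl halide and a semihydrogenation.
- A stereoretentive coupling simply transfers a geometry fixed beforehand in a small molecule.
- The two boronates of 9 are equivalent, so only one mono-adduct can form. However, only stoichiometry restrains the second coupling, and this is the price of the plan.
- The free hydroxyl of 13 at least separates it cleanly from 9 and from the double adduct on silica.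

**C3'–B and C5'–B (9 to 6 and 7).** Both C–B bonds are cut at once, back to flavanone 6 and bis(pinacolato)diboron 7, with monoboronate 8 lying on the way.
- Electrophilic halogenation would go to ring A.
- Directed ortho-metalation is incompatible with the ketone and its acidic C3–H bonds.
- Carrying two handles in from the start would need a tetrasubstituted arene that is not commercial.
- Precursor 6 has no alkene, no boron and an unfunctionalised ring B.
- The forward reaction must pick two of six aromatic C–H bonds, run twice, and leave C2 and the ketone alone.

**C2–C1' (6 to 4 and 5).** This cut removes ring B and the stereocentre together and leads to the flat, achiral chromone 4 and commercial boronic acid 5.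
- The neighbouring O1–C2 cut (chalcone cyclisation) needs base that phenolic silyl ethers do not tolerate, and its asymmetric versions need an extra activating group.
- The forward reaction must add an aryl group to one face of an electron-rich vinylogous ester without over-addition to the product ketone.

**O1–C2 and C2–C3 (4 to 2 to 1).** C2 of the chromone is a one-carbon unit, supplied by a formamide acetal through enaminone 3, which leaves acetophenone 2.
- Silylating before ring closure avoids having to silylate a chelated 5-hydroxychromone.
- In phloroacetophenone 1 the two ortho hydroxyls are equivalent and only one can be chelated at a time. Two silyl groups therefore go on and the third hydroxyl stays free for the ring closure.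

**C–I and two C–H bonds (12 to 11 to 10).** The Z-iodoalkene is traced to iodoalkyne 11 by removing two syn hydrogen atoms, and 11 to commercial 2-methylbut-3-yn-2-ol 10 by removing iodine. All five carbons and the carbinol are bought, and the only demand is a metal-free syn reduction that spares the C–I bond.

## Roads not taken

**Alternative 1:** The cut is C4a–C5 in ring A. The arene is unravelled to a polyketide-like chain on an enantiopure dihydropyranone, methyl 4-[(2S)-2-(3-bromo-4-methoxy-5-prenylphenyl)-4-oxo-3,4-dihydro-2H-pyran-6-yl]-3-oxobutanoate A1. In the forward step a mild base such as Mg(OMe)2 would form the extended enolate, C4a would attack the ester carbon, and tautomerisation would give (S)-3'-bromo-5,7-dihydroxy-4'-methoxy-5'-prenylflavanone A2.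

*Merits*
- Ring A appears with both phenols free, so no protection is needed.
- The stereocentre can come from a catalytic asymmetric hetero-Diels–Alder reaction.
- Bromine and prenyl are different from the outset, so no statistical coupling is needed. This is a clear advantage over step 7.

*Weak points*
- The trisubstituted benzaldehyde behind A1 takes several classical steps.
- A1 has three acidic sites, so aldol-type closure onto the C4 carbonyl competes with the Claisen mode.
- Enolisation toward C3 can expel O1 under exactly the basic conditions required, which endangers C2.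
- A2 is still one hindered aryl bromide coupling short of the target. That coupling must be run in base on a free dihydroxyflavanone, or after a reprotection that gives back the advantage.

*Comparison:* The chosen plan sets against this a commercial ring B building block, a shorter sequence, and a known reaction type in every step.

**Alternative 2:** The cut removes both C–CH3 bonds of the carbinol and restores a lactone. Ring B becomes the benzo ring of 6-[(2S,4S)-5,7-bis(tert-butyldimethylsilyloxy)-4-hydroxychroman-2-yl]-8-prenylcoumarin A3. In the forward step excess MeLi with CeCl3 adds twice to the lactone carbonyl and releases the (2S,4S)-flavan-4-ol A4, which carries a free 4'-phenol, the prenyl group and the Z-hydroxyalkenyl chain.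

*Merits*
- The Z geometry is guaranteed by the ring and does not depend on a stereoretentive coupling, which is more secure than step 7.
- The two ortho positions are differentiated.
- At the flavan-4-ol level C2 is immune to base.

*Weak points*
- A4 is an ortho-hydroxy Z-cinnamyl tertiary alcohol, the classical precursor of a 2,2-dimethyl-2H-chromene. Traces of acid, even silica, can close that ring before O4' is methylated.
- The ketone must be reduced beforehand and reoxidised afterwards, with a temporary stereocentre at C4.
- Three further steps follow the key step (O-methylation, oxidation, desilylation).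
- Excess MeLi can attack phenolic silyl ethers at silicon.
- The coumarin building block is not commercial.

*Comparison:* The chosen plan keeps O4' methylated throughout, so the chromene pathway does not exist, and it needs no redox detour. It pays with a geometry that must survive two palladium steps.

**Alternative 3:** The cuts are O1–C8a and C4–C4a. Ring A comes from 3,5-bis(methoxymethoxy)-2-(trimethylsilyl)phenyl trifluoromethanesulfonate A5. The rest comes from methyl (3S)-3-(3-bromo-4-methoxy-5-prenylphenyl)-3-(triethylsilyloxy)propanoate A6. With CsF the aryne and the alkoxide are released together. The alkoxide adds to C8a and the C4a anion attacks the ester, giving (S)-3'-bromo-4'-methoxy-5'-prenyl-5,7-bis(methoxymethoxy)flavanone A7.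

*Merits*
- It is the most convergent of the four plans, forming two bonds and ring C in one step.
- The C5 alkoxy group steers the nucleophile to C8a.
- The stereocentre can come from a reliable asymmetric β-keto ester hydrogenation, and its C–O bond is never broken.
- Bromine and prenyl are already differentiated.

*Weak points*
- A β-alkoxide of an ester with a para-methoxyaryl group is prone to retro-aldol cleavage and to elimination to the cinnamate.
- The aryl anion may be protonated before it acylates.
- The annulation is established for phenoxide-type nucleophiles, not for secondary benzylic alkoxides.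
- A5 takes several steps from phloroglucinol.
- Silyl protection is excluded by the fluoride, so the acetals of A7 must later be removed with acid in the presence of the tertiary allylic alcohol.

*Comparison:* The chosen plan is less convergent and has a statistical step. Its key reaction rests on firmer ground, however, and its protecting groups come off under buffered fluoride.

Key step: step 4

Assumption: the (S)-configured biaryl diphosphine of step 3 is taken to give the 2S product by analogy with its known sense of addition to 2-cyclohexenone; if the circular dichroism check on 6 shows the opposite sense, the (R)-ligand is used and nothing else changes.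

## Route

Step 1
Reactants: 1 2,4,6-trihydroxyacetophenone (phloroacetophenone, dried)
Product: 2 1-[2-hydroxy-4,6-bis(triisopropylsilyloxy)phenyl]ethanone
Conditions: TIPSCl (2.2 equiv), imidazole (5 equiv), DMF, 0 °C to rt
Reagents that add atoms: triisopropylsilyl chloride, CC(C)[Si](Cl)(C(C)C)C(C)C
Why: Selective O-silylation; the para hydroxyl and one of the two equivalent ortho hydroxyls react, while the last one is held in a hydrogen bond to the acetyl oxygen and is crowded, the selectivity well known for 4,6-di-O-protection of phloroacetophenone.

Step 2
Reactants: 2 1-[2-hydroxy-4,6-bis(triisopropylsilyloxy)phenyl]ethanone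
Product: 4 5,7-bis(triisopropylsilyloxy)-4H-chromen-4-one, via enaminone 3 (not isolated)
Conditions: Me2NCH(OMe)2 (3 equiv), toluene, 90 °C; evaporate; p-TsOH·H2O (1.5 equiv), CH2Cl2, rt
Reagents that add atoms: N,N-dimethylformamide dimethyl acetal, COC(OC)N(C)C
Why: Enaminone route to chromones; the methyl ketone condenses with the formamide acetal, and acid then lets the free phenol add to the β-carbon and expels dimethylamine. The sequence is standard for 2-hydroxy-4,6-dialkoxyacetophenones, and aryl TIPS ethers tolerate both the warm neutral and the mildly acidic stage.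

Step 3
Reactants: 4 5,7-bis(triisopropylsilyloxy)-4H-chromen-4-one; 5 4-methoxyphenylboronic acid
Product: 6 (2S)-2-(4-methoxyphenyl)-5,7-bis(triisopropylsilyloxy)-2,3-dihydro-4H-chromen-4-one
Conditions: [RhCl(C2H4)2]2 (1.5 mol%), (S)-MeO-F12-BIPHEP [(S)-6,6'-dimethoxy-2,2'-bis{bis(3,4,5-trifluorophenyl)phosphino}biphenyl] (3.3 mol%), 5 (2 equiv), aq. KOH (0.1 equiv), CH2Cl2/H2O 10:1, rt
Reagents that add atoms: none
Why: Hayashi–Miyaura asymmetric 1,4-addition, a reaction known for chromones including 5,7-dioxygenated ones; the aryl complex of monovalent rhodium inserts C2=C3 and the oxa-π-allyl rhodium species is hydrolysed. C2 is set by the ligand, whose quadrant pattern leaves only one face of the flat acceptor open, and the configuration of 6 is checked by circular dichroism against the rule for 2S-flavanones. The electron-poor diphosphine allows room temperature, and CH2Cl2 with only catalytic base disfavours 1,2-addition to the product and opening of ring C.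

Step 4
Reactants: 6 (2S)-2-(4-methoxyphenyl)-5,7-bis(triisopropylsilyloxy)-2,3-dihydro-4H-chromen-4-one; 7 bis(pinacolato)diboron
Product: 9 (2S)-2-[4-methoxy-3,5-bis(4,4,5,5-tetramethyl-1,3,2-dioxaborolan-2-yl)phenyl]-5,7-bis(triisopropylsilyloxy)-2,3-dihydro-4H-chromen-4-one, via monoboronate 8 (not isolated)
Conditions: [Ir(OMe)(cod)]2 (5 mol%), 4,4'-di-tert-butyl-2,2'-bipyridine (10 mol%), 7 (3 equiv), THF, 80 °C, sealed vessel
Reagents that add atoms: none
Why: Ishiyama–Miyaura–Hartwig aromatic C–H borylation, the closest known case being para-substituted anisoles, which are borylated next to the methoxy group when the para substituent is branched. The precatalyst, the bipyridine and 7 form a 16-electron tris(boryl) complex of trivalent iridium; it cleaves the most accessible aromatic C–H bond by oxidative addition to a pentavalent iridium hydride, C–B reductive elimination releases the aryl boronate, and 7 or the pinacolborane formed restores the tris(boryl) complex. The first cycle gives monoboronate 8, and the second acts on the remaining C–H bond ortho to the methoxy group to give 9. No ring is closed and no stereocentre is made; C2 is a spectator, and the neutral aprotic medium shuts the retro-oxa-Michael path to the chalcone. Site selectivity among six aromatic C–H bonds is needed: C6–H lies between two OTIPS groups, C8–H between O1 and the 7-OTIPS group (geared toward C8 by the 5-OTIPS group), and C2'–H and C6'–H next to the branched carbon C2, whereas the methoxy group can turn its methyl group away or out of the ring plane. The second borylation is the slower one because the methoxy group of 8 must leave the ring plane, hence the excess of 7, the high loading and 80 °C; any 8 left over is separated and resubmitted. Chemoselectivity is secured by the substrate: the C4 ketone has no ortho C–H bond to direct the catalyst to, it is an electron-rich and doubly ortho-substituted carbonyl that resists pinacolborane, TIPS has no Si–CH3 bond, and no alkene is present yet.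

Step 5
Reactants: 10 2-methylbut-3-yn-2-ol
Product: 11 4-iodo-2-methylbut-3-yn-2-ol
Conditions: NIS (1.1 equiv), AgNO3 (10 mol%), acetone, rt, dark
Reagents that add atoms: N-iodosuccinimide, O=C1CCC(=O)N1I
Why: Silver-catalysed electrophilic iodination of a terminal alkyne through the silver acetylide, a standard reaction in which the tertiary alcohol is inert.

Step 6
Reactants: 11 4-iodo-2-methylbut-3-yn-2-ol
Product: 12 (Z)-4-iodo-2-methylbut-3-en-2-ol
Conditions: 2-nitrobenzenesulfonyl hydrazide (2 equiv), Et3N, THF/i-PrOH 1:1, rt, dark
Reagents that add atoms: none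
Why: Diimide reduction; diimide released from the hydrazide transfers both hydrogen atoms to one face through a cyclic transition state, so a 1-iodoalkyne gives the Z-iodoalkene. No metal hydride is involved, so the C–I bond stays, and the iodoalkene is reduced more slowly than the alkyne, which limits over-reduction.

Step 7
Reactants: 9 (2S)-2-[4-methoxy-3,5-bis(4,4,5,5-tetramethyl-1,3,2-dioxaborolan-2-yl)phenyl]-5,7-bis(triisopropylsilyloxy)-2,3-dihydro-4H-chromen-4-one; 12 (Z)-4-iodo-2-methylbut-3-en-2-ol
Product: 13 (2S)-2-{3-[(1Z)-3-hydroxy-3-methylbut-1-en-1-yl]-4-methoxy-5-(4,4,5,5-tetramethyl-1,3,2-dioxaborolan-2-yl)phenyl}-5,7-bis(triisopropylsilyloxy)-2,3-dihydro-4H-chromen-4-one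
Conditions: Pd(PPh3)4 (5 mol%), 12 (0.8 equiv, slow addition), 2 M aq. K3PO4 (2 equiv), THF, 35–40 °C, dark
Reagents that add atoms: none
Why: Suzuki–Miyaura coupling; oxidative addition of zerovalent palladium into the alkenyl C–I bond and the reductive elimination both proceed with retention, so the Z geometry of 12 is carried into 13. The two boronates of 9 are equivalent, so only one mono-adduct exists; the iodide is kept limiting, unreacted 9 is recovered, and the hydroxyl group separates 13 from 9 and from the double adduct. An alkenyl iodide couples near room temperature, which keeps the exposure of C2 and the silyl ethers to base short.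

Step 8
Reactants: 13 (2S)-2-{3-[(1Z)-3-hydroxy-3-methylbut-1-en-1-yl]-4-methoxy-5-(4,4,5,5-tetramethyl-1,3,2-dioxaborolan-2-yl)phenyl}-5,7-bis(triisopropylsilyloxy)-2,3-dihydro-4H-chromen-4-one; 14 prenyl bromide (1-bromo-3-methylbut-2-ene)
Product: 15 (2S)-2-{3-[(1Z)-3-hydroxy-3-methylbut-1-en-1-yl]-4-methoxy-5-(3-methylbut-2-en-1-yl)phenyl}-5,7-bis(triisopropylsilyloxy)-2,3-dihydro-4H-chromen-4-one
Conditions: Pd(dppf)Cl2·CH2Cl2 (5 mol%), 14 (2 equiv), K3PO4 (3 equiv), H2O (5 equiv), THF, 40 °C
Reagents that add atoms: none
Why: Allyl–aryl Suzuki–Miyaura coupling; 14 gives a π-prenyl complex of divalent palladium, the boronate transfers the aryl group, and reductive elimination forms the bond at the unsubstituted allyl terminus, which gives the linear prenyl arene as known for aryl boron reagents with prenyl halides. The small amount of water activates the boronate while limiting solvolysis of 14, and the tertiary alcohol is not alkylated by phosphate base.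

Step 9
Reactants: 15 (2S)-2-{3-[(1Z)-3-hydroxy-3-methylbut-1-en-1-yl]-4-methoxy-5-(3-methylbut-2-en-1-yl)phenyl}-5,7-bis(triisopropylsilyloxy)-2,3-dihydro-4H-chromen-4-one
Product: 16 (2S)-5,7-dihydroxy-2-{3-[(1Z)-3-hydroxy-3-methylbut-1-en-1-yl]-4-methoxy-5-(3-methylbut-2-en-1-yl)phenyl}-2,3-dihydro-4H-chromen-4-one
Conditions: Bu4NF/AcOH 1:1 (3 equiv), THF, 0 °C
Reagents that add atoms: none
Why: Fluoride cleavage of aryl silyl ethers; acetic acid protonates each phenoxide as it forms, so the medium is never basic enough to open ring C nor acidic enough to ionise the tertiary allylic alcohol or touch the prenyl group.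

## Compound list

1 | 2,4,6-trihydroxyacetophenone | CC(=O)c1c(O)cc(O)cc1O | starting material
2 | 1-[2-hydroxy-4,6-bis(triisopropylsilyloxy)phenyl]ethanone | CC(=O)c1c(O)cc(O[Si](C(C)C)(C(C)C)C(C)C)cc1O[Si](C(C)C)(C(C)C)C(C)C | intermediate
3 | (E)-3-(dimethylamino)-1-[2-hydroxy-4,6-bis(triisopropylsilyloxy)phenyl]prop-2-en-1-one | CN(C)/C=C/C(=O)c1c(O)cc(O[Si](C(C)C)(C(C)C)C(C)C)cc1O[Si](C(C)C)(C(C)C)C(C)C | intermediate
4 | 5,7-bis(triisopropylsilyloxy)-4H-chromen-4-one | O=c1ccoc2cc(O[Si](C(C)C)(C(C)C)C(C)C)cc(O[Si](C(C)C)(C(C)C)C(C)C)c12 | intermediate
5 | 4-methoxyphenylboronic acid | COc1ccc(B(O)O)cc1 | starting material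
6 | (S)-4'-methoxy-5,7-bis(triisopropylsilyloxy)flavanone | COc1ccc([C@@H]2CC(=O)c3c(O[Si](C(C)C)(C(C)C)C(C)C)cc(O[Si](C(C)C)(C(C)C)C(C)C)cc3O2)cc1 | intermediate
7 | bis(pinacolato)diboron | CC1(C)OB(OC1(C)C)B1OC(C)(C)C(C)(C)O1 | starting material
8 | (S)-4'-methoxy-3'-(pinacolboryl)-5,7-bis(triisopropylsilyloxy)flavanone | COc1ccc([C@@H]2CC(=O)c3c(O[Si](C(C)C)(C(C)C)C(C)C)cc(O[Si](C(C)C)(C(C)C)C(C)C)cc3O2)cc1B4OC(C)(C)C(C)(C)O4 | intermediate
9 | (S)-4'-methoxy-3',5'-bis(pinacolboryl)-5,7-bis(triisopropylsilyloxy)flavanone | COc1c(B2OC(C)(C)C(C)(C)O2)cc([C@@H]3CC(=O)c4c(O[Si](C(C)C)(C(C)C)C(C)C)cc(O[Si](C(C)C)(C(C)C)C(C)C)cc4O3)cc1B5OC(C)(C)C(C)(C)O5 | intermediate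
10 | 2-methylbut-3-yn-2-ol | CC(C)(O)C#C | starting material
11 | 4-iodo-2-methylbut-3-yn-2-ol | CC(C)(O)C#CI | intermediate
12 | (Z)-4-iodo-2-methylbut-3-en-2-ol | CC(C)(O)/C=C\I | intermediate
13 | (S)-3'-[(Z)-3-hydroxy-3-methylbut-1-enyl]-4'-methoxy-5'-(pinacolboryl)-5,7-bis(triisopropylsilyloxy)flavanone | COc1c(/C=C\C(C)(C)O)cc([C@@H]2CC(=O)c3c(O[Si](C(C)C)(C(C)C)C(C)C)cc(O[Si](C(C)C)(C(C)C)C(C)C)cc3O2)cc1B4OC(C)(C)C(C)(C)O4 | intermediate
14 | prenyl bromide | CC(C)=CCBr | starting material
15 | (S)-3'-[(Z)-3-hydroxy-3-methylbut-1-enyl]-4'-methoxy-5'-prenyl-5,7-bis(triisopropylsilyloxy)flavanone | COc1c(/C=C\C(C)(C)O)cc([C@@H]2CC(=O)c3c(O[Si](C(C)C)(C(C)C)C(C)C)cc(O[Si](C(C)C)(C(C)C)C(C)C)cc3O2)cc1CC=C(C)C | intermediate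
16 | (S)-5,7-dihydroxy-3'-[(Z)-3-hydroxy-3-methylbut-1-enyl]-4'-methoxy-5'-prenylflavanone | COc1c(/C=C\C(C)(C)O)cc([C@@H]2CC(=O)c3c(O)cc(O)cc3O2)cc1CC=C(C)C | target

## Step count and least certain steps

Total step count: 9. Longest linear sequence: 7 (steps 1, 2, 3, 4, 7, 8, 9); steps 5 and 6 form the side branch. Enantiomeric purity is to be checked on a chiral stationary phase after steps 3, 7, 8 and 9.

**Step 4 (key step).**
- *Risk:* The reaction may stall at monoboronate 8. With one boryl neighbour in place the methoxy group turns its methyl group toward the remaining ortho C–H bond, and the catalyst may decay before the slower second cycle is complete.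
- *Risk:* Forcing time or temperature invites erosion of site selectivity (attack next to C2 on ring B or at C8 on ring A). It also invites slow reduction of the C4 carbonyl by the accumulating pinacolborane.
- *Fallback:* It sets out from chromone 4, comes back at 9, and brings the two handles in as halogens.
  - Commercial 2,6-dibromoanisole is borylated at its only unhindered position, para to the methoxy group, to give 2-(3,5-dibromo-4-methoxyphenyl)-4,4,5,5-tetramethyl-1,3,2-dioxaborolane F1.
  - NaIO4 and NH4OAc in aqueous acetone cleave the pinacol ester to 3,5-dibromo-4-methoxyphenylboronic acid F2.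
  - The conditions of step 3, which leave aryl bromides untouched, add F2 to 4 and give (S)-3',5'-dibromo-4'-methoxy-5,7-bis(triisopropylsilyloxy)flavanone F3.
  - A twofold Miyaura borylation (Pd(dppf)Cl2, 7, KOAc, dioxane, 90 °C) converts F3 into 9.

**Step 7.**
- *Risk:* The main weakness is over-coupling. The remaining boronate of 13 should react at a rate similar to those of 9. For equal reactivity per site, statistics cap the mono-adduct near one half of the material in a single pass, so recovery and recycling of 9 are part of the step.
- *Risk:* Lesser dangers are base-induced opening of ring C with loss of enantiomeric purity, protodeboronation of the surviving boronate, and Z to E drift through palladium hydride species.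
- *Fallback:* It removes the statistical element by making the two ortho positions different from the start. It sets out from chromone 4 and comes back at 13.
  - Commercial 3-bromo-4-methoxyphenylboronic acid is added to 4 under the conditions of step 3 to give (S)-3'-bromo-4'-methoxy-5,7-bis(triisopropylsilyloxy)flavanone F4.
  - A single iridium-catalysed borylation at the one open position ortho to the methoxy group gives (S)-3'-bromo-4'-methoxy-5'-(pinacolboryl)-5,7-bis(triisopropylsilyloxy)flavanone F5.
  - At room temperature Pd(PPh3)4 inserts into the alkenyl C–I bond of 12 far faster than into the hindered, electron-rich aryl C–Br bond. The Suzuki–Miyaura coupling therefore gives (S)-3'-bromo-5'-[(Z)-3-hydroxy-3-methylbut-1-enyl]-4'-methoxy-5,7-bis(triisopropylsilyloxy)flavanone F6.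
  - Miyaura borylation of the bromide (Pd(dppf)Cl2, 7, KOAc, dioxane, 80 °C) then gives 13.

**Step 8.**
- *Risk:* Bond formation at the tertiary allyl terminus (reverse prenylation).
- *Risk:* Solvolysis of 14 or protodeboronation outrunning the coupling.
- *Risk:* Loss of the 7-O-silyl group followed by O-prenylation.
- *Risk:* Ionisation or isomerisation of the Z-allylic alcohol by palladium.
- *Fallback:* It sets out from 9 and comes back at 15. It reverses the order of the two couplings and builds the prenyl group in two stages.
  - Mono-allylation of 9 with limiting allyl bromide (Pd(dppf)Cl2, K3PO4, THF) has no regiochemical issue because both allyl termini are alike. It gives (S)-3'-allyl-4'-methoxy-5'-(pinacolboryl)-5,7-bis(triisopropylsilyloxy)flavanone F7.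
  - Cross-metathesis with 2-methylbut-2-ene (second-generation Grubbs catalyst, CH2Cl2, 40 °C), run while no Z-alkene is present, gives (S)-4'-methoxy-5'-(pinacolboryl)-3'-prenyl-5,7-bis(triisopropylsilyloxy)flavanone F8.
  - Coupling of F8 with an excess of 12 under the conditions of step 7 gives 15, so the Z-alkenyl carbinol never meets a π-allyl palladium species.

**Step 3.**
- *Risk:* Insertion may be sluggish because 4 is a doubly donor-substituted vinylogous ester crowded at the peri position. Protodeboronation of 5 could then outrun the addition, and the level of facial selectivity on this hindered acceptor is not assured.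
- *Fallback:* It sets out from 4 and 5, comes back at 6, and separates bond formation from stereocontrol.
  - The more reactive achiral catalyst [Rh(OH)(cod)]2 (dioxane/H2O, 40 °C) gives racemic 4'-methoxy-5,7-bis(triisopropylsilyloxy)flavanone F9.
  - A kinetic resolution by Noyori-type asymmetric transfer hydrogenation follows (RuCl(p-cymene)[(R,R)-TsDPEN], HCO2H/Et3N, EtOAc). By the usual aryl ketone model it forms 4R alcohols and should consume the 2R ketone through the favoured cis-selective hydride delivery.
  - This converts the unwanted enantiomer into (2R,4R)-4'-methoxy-5,7-bis(triisopropylsilyloxy)flavan-4-ol F10 and leaves 6, which is separated by chromatography.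

## Further compounds

F1 | step 4 | 2-(3,5-dibromo-4-methoxyphenyl)-4,4,5,5-tetramethyl-1,3,2-dioxaborolane | COc1c(Br)cc(B2OC(C)(C)C(C)(C)O2)cc1Br
F2 | step 4 | 3,5-dibromo-4-methoxyphenylboronic acid | COc1c(Br)cc(B(O)O)cc1Br
F3 | step 4 | (S)-3',5'-dibromo-4'-methoxy-5,7-bis(triisopropylsilyloxy)flavanone | COc1c(Br)cc([C@@H]2CC(=O)c3c(O[Si](C(C)C)(C(C)C)C(C)C)cc(O[Si](C(C)C)(C(C)C)C(C)C)cc3O2)cc1Br
F4 | step 7 | (S)-3'-bromo-4'-methoxy-5,7-bis(triisopropylsilyloxy)flavanone | COc1ccc([C@@H]2CC(=O)c3c(O[Si](C(C)C)(C(C)C)C(C)C)cc(O[Si](C(C)C)(C(C)C)C(C)C)cc3O2)cc1Br
F5 | step 7 | (S)-3'-bromo-4'-methoxy-5'-(pinacolboryl)-5,7-bis(triisopropylsilyloxy)flavanone | COc1c(Br)cc([C@@H]2CC(=O)c3c(O[Si](C(C)C)(C(C)C)C(C)C)cc(O[Si](C(C)C)(C(C)C)C(C)C)cc3O2)cc1B4OC(C)(C)C(C)(C)O4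
F6 | step 7 | (S)-3'-bromo-5'-[(Z)-3-hydroxy-3-methylbut-1-enyl]-4'-methoxy-5,7-bis(triisopropylsilyloxy)flavanone | COc1c(/C=C\C(C)(C)O)cc([C@@H]2CC(=O)c3c(O[Si](C(C)C)(C(C)C)C(C)C)cc(O[Si](C(C)C)(C(C)C)C(C)C)cc3O2)cc1Br
F7 | step 8 | (S)-3'-allyl-4'-methoxy-5'-(pinacolboryl)-5,7-bis(triisopropylsilyloxy)flavanone | COc1c(CC=C)cc([C@@H]2CC(=O)c3c(O[Si](C(C)C)(C(C)C)C(C)C)cc(O[Si](C(C)C)(C(C)C)C(C)C)cc3O2)cc1B4OC(C)(C)C(C)(C)O4
F8 | step 8 | (S)-4'-methoxy-5'-(pinacolboryl)-3'-prenyl-5,7-bis(triisopropylsilyloxy)flavanone | COc1c(CC=C(C)C)cc([C@@H]2CC(=O)c3c(O[Si](C(C)C)(C(C)C)C(C)C)cc(O[Si](C(C)C)(C(C)C)C(C)C)cc3O2)cc1B4OC(C)(C)C(C)(C)O4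
F9 | step 3 | racemic 4'-methoxy-5,7-bis(triisopropylsilyloxy)flavanone | COc1ccc(C2CC(=O)c3c(O[Si](C(C)C)(C(C)C)C(C)C)cc(O[Si](C(C)C)(C(C)C)C(C)C)cc3O2)cc1
F10 | step 3 | (2R,4R)-4'-methoxy-5,7-bis(triisopropylsilyloxy)flavan-4-ol | COc1ccc([C@H]2C[C@@H](O)c3c(O[Si](C(C)C)(C(C)C)C(C)C)cc(O[Si](C(C)C)(C(C)C)C(C)C)cc3O2)cc1
A1 | alternative 1 | methyl 4-[(2S)-2-(3-bromo-4-methoxy-5-prenylphenyl)-4-oxo-3,4-dihydro-2H-pyran-6-yl]-3-oxobutanoate | COc1c(Br)cc([C@@H]2CC(=O)C=C(CC(=O)CC(=O)OC)O2)cc1CC=C(C)C
A2 | alternative 1 | (S)-3'-bromo-5,7-dihydroxy-4'-methoxy-5'-prenylflavanone | COc1c(Br)cc([C@@H]2CC(=O)c3c(O)cc(O)cc3O2)cc1CC=C(C)C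
A3 | alternative 2 | 6-[(2S,4S)-5,7-bis(tert-butyldimethylsilyloxy)-4-hydroxychroman-2-yl]-8-prenylcoumarin | O=C1C=Cc2cc([C@@H]3C[C@H](O)c4c(O[Si](C)(C)C(C)(C)C)cc(O[Si](C)(C)C(C)(C)C)cc4O3)cc(CC=C(C)C)c2O1
A4 | alternative 2 | (2S,4S)-5,7-bis(tert-butyldimethylsilyloxy)-4'-hydroxy-3'-[(Z)-3-hydroxy-3-methylbut-1-enyl]-5'-prenylflavan-4-ol | Oc1c(/C=C\C(C)(C)O)cc([C@@H]2C[C@H](O)c3c(O[Si](C)(C)C(C)(C)C)cc(O[Si](C)(C)C(C)(C)C)cc3O2)cc1CC=C(C)C
A5 | alternative 3 | 3,5-bis(methoxymethoxy)-2-(trimethylsilyl)phenyl trifluoromethanesulfonate | COCOc1cc(OCOC)c([Si](C)(C)C)c(OS(=O)(=O)C(F)(F)F)c1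
A6 | alternative 3 | methyl (3S)-3-(3-bromo-4-methoxy-5-prenylphenyl)-3-(triethylsilyloxy)propanoate | COc1c(Br)cc([C@H](CC(=O)OC)O[Si](CC)(CC)CC)cc1CC=C(C)C
A7 | alternative 3 | (S)-3'-bromo-4'-methoxy-5'-prenyl-5,7-bis(methoxymethoxy)flavanone | COc1c(Br)cc([C@@H]2CC(=O)c3c(OCOC)cc(OCOC)cc3O2)cc1CC=C(C)C
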